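**Plan**

Atoms carry germacrane numbers (ring C1–C10; C11, C12, C13 on C7; C14 on C10; C15 on C4). The feature used is the unit C3(OAc)–C4=C5–C6(O-lactone) of the ten-membered ring, a (Z)-2-ene-1,4-diol diester with its two oxygens trans, next to C7 with the C11(=C13)–C12 acrylic acid: the retron of a 1,4-acyloxylactonization of a ring 1,3-diene C3=C4–C5=C6.
Retrosynthesis: (a) the lactone O–C6 bond and the C3–OAc bond are cut together, giving an all-cis cyclodecatriene acrylic acid; (b) the ten-membered ring is cut at C1–C10 (alkenyl iodide plus aldehyde); (c) the chain is cut at C9=C10, at C6–C7 (alkyne plus epoxy alcohol), at C4–C5 and at C7–C11.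
Forward: a C7–C9/C11–C13 epoxy alcohol and a C1–C6 enyne are joined at C6–C7, the alkyne is reduced to the Z C5=C6 alkene, C9 is turned into the (Z)-alkenyl iodide, O8 is angeloylated, the ten-membered ring is closed at C1–C10, C12 (carried as a silyl-protected allylic alcohol) is raised to the acid, and the γ-lactone ring is closed last, in the step that also installs the C3 acetate.
Stereochemistry: C7 and C8 from a Sharpless epoxidation and an invertive epoxide opening; C1 from ligand control in the ring closure; C6 and C3 from the key step (C6 through the C7 tether, cis ring fusion; C3 through acetate delivery from palladium, trans to O6); the three Z ring alkenes from two Stork–Zhao olefinations and a Lindlar reduction; the Z ester from angelic acid.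

Key step: step 18

Remark: TBS = tert-butyldimethylsilyl, TBDPS = tert-butyldiphenylsilyl, TES = triethylsilyl, angeloyl = (2Z)-2-methylbut-2-enoyl; the free secondary allylic C1 hydroxyl is assumed to tolerate Pd(OAc)2/benzoquinone in AcOH at room temperature and is therefore left unprotected after the ring closure.

**Route**

Step 1
Reactants: 1 2-bromoprop-2-en-1-ol
Product: 2 [(2-bromoprop-2-en-1-yl)oxy](tert-butyl)diphenylsilane
Conditions: TBDPSCl, imidazole, CH2Cl2, 0 °C to rt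
Reagents that add atoms: tert-butyl(chloro)diphenylsilane, CC(C)(C)[Si](Cl)(c1ccccc1)c1ccccc1
Why: Silylation of a primary alcohol (hydroxyl protection); the TBDPS ether is chosen because it must outlast the TES and primary TBS ethers that are removed in steps 9, 11 and 13.

Step 2
Reactants: 2 [(2-bromoprop-2-en-1-yl)oxy](tert-butyl)diphenylsilane; 3 (2E)-3-(tributylstannyl)prop-2-en-1-ol
Product: 4 (2E)-4-[(TBDPS-oxy)methyl]penta-2,4-dien-1-ol
Conditions: Pd(PPh3)4 (5 mol %), CuI (10 mol %), DMF, 50 °C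
Reagents that add atoms: none
Why: Stille coupling of an alkenyl bromide with an (E)-alkenylstannane should form the C7–C11 bond with retention of the E geometry and tolerates the free allylic alcohol.

Step 3
Reactants: 4 (2E)-4-[(TBDPS-oxy)methyl]penta-2,4-dien-1-ol
Product: 5 {(2R,3R)-3-[3-(TBDPS-oxy)prop-1-en-2-yl]oxiran-2-yl}methanol
Conditions: Ti(OiPr)4 (10 mol %), D-(−)-diethyl tartrate (12 mol %), t-BuOOH, 4 Å molecular sieves, CH2Cl2, −20 °C
Reagents that add atoms: tert-butyl hydroperoxide, CC(C)(C)OO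
Why: Sharpless asymmetric epoxidation: the titanium tartrate complex should epoxidise only the allylic-alcohol alkene (C7=C8), and D-(−)-tartrate delivers oxygen to the face that gives the (2R,3R) epoxide, which fixes C8 and, after inversion in step 6, C7.

Step 4
Reactants: 6 3-(TBS-oxy)propanal
Product: 7 tert-butyl{[(3Z)-4-iodopent-3-en-1-yl]oxy}dimethylsilane
Conditions: [Ph3PEt]I, n-BuLi, THF, rt; I2, −78 °C; NaN(SiMe3)2, −20 °C; then 6, −78 °C to rt
Reagents that add atoms: ethyltriphenylphosphonium iodide, CC[P+](c1ccccc1)(c1ccccc1)c1ccccc1.[I-]; iodine, II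
Why: Stork–Zhao olefination (Wittig reaction of the α-iodo ylide Ph3P=C(I)CH3) should give the (Z)-2-iodoalkene under kinetic control and so sets the geometry of the future C3=C4 bond.

Step 5
Reactants: 7 tert-butyl{[(3Z)-4-iodopent-3-en-1-yl]oxy}dimethylsilane
Product: 8 tert-butyl(dimethyl){[(3Z)-4-methylhex-3-en-5-yn-1-yl]oxy}silane
Conditions: HC≡CMgBr, ZnBr2, THF, 0 °C; then 7, Pd(PPh3)4 (5 mol %), rt
Reagents that add atoms: ethynylmagnesium bromide, C#C[Mg]Br
Why: Negishi coupling of the alkenyl iodide with ethynylzinc bromide should proceed with retention at C4 and give the terminal enyne directly.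

Step 6
Reactants: 8 tert-butyl(dimethyl){[(3Z)-4-methylhex-3-en-5-yn-1-yl]oxy}silane; 5 {(2R,3R)-3-[3-(TBDPS-oxy)prop-1-en-2-yl]oxiran-2-yl}methanol
Product: 11 (2S,3S)-3-[(3Z)-3-methyl-6-(TBS-oxy)hex-3-en-1-yn-1-yl]-4-[(TBDPS-oxy)methyl]pent-4-ene-1,2-diol, via lithium acetylide 9 (not isolated), via alkynylalane 10 (not isolated)
Conditions: 8 (3 equiv), n-BuLi, toluene, 0 °C; Et2AlCl, 0 °C; then 5, toluene–CH2Cl2, 0 °C to rt; aq. potassium sodium tartrate
Reagents that add atoms: none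
Why: Alkynylalane opening of a 2,3-epoxy alcohol: the aluminium alkoxide activates the epoxide and the alkynyl group should attack C3 of the epoxy alcohol (C7, also the allylic position) with inversion, which sets C7 and places O8 and C6 anti while C8 is untouched.

Step 7
Reactants: 11 (2S,3S)-3-[(3Z)-3-methyl-6-(TBS-oxy)hex-3-en-1-yn-1-yl]-4-[(TBDPS-oxy)methyl]pent-4-ene-1,2-diol
Product: 12 (2S,3S)-3-[(1Z,3Z)-3-methyl-6-(TBS-oxy)hexa-1,3-dien-1-yl]-4-[(TBDPS-oxy)methyl]pent-4-ene-1,2-diol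
Conditions: H2 (1 atm), Pd/CaCO3 poisoned with Pb(OAc)2 (Lindlar catalyst), quinoline, EtOAc, rt
Reagents that add atoms: none
Why: Lindlar semi-hydrogenation adds hydrogen syn to the alkyne only and should give the Z C5=C6 bond of the (Z,Z)-diene.

Step 8
Reactants: 12 (2S,3S)-3-[(1Z,3Z)-3-methyl-6-(TBS-oxy)hexa-1,3-dien-1-yl]-4-[(TBDPS-oxy)methyl]pent-4-ene-1,2-diol
Product: 13 (2S,3S)-3-[(1Z,3Z)-3-methyl-6-(TBS-oxy)hexa-1,3-dien-1-yl]-4-[(TBDPS-oxy)methyl]-1,2-bis(TES-oxy)pent-4-ene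
Conditions: TESCl (3 equiv), imidazole, DMF, 0 °C to rt
Reagents that add atoms: chlorotriethylsilane, CC[Si](Cl)(CC)CC
Why: Exhaustive silylation (hydroxyl protection) gives the bis-TES ether that the selective oxidation of step 9 requires.

Step 9
Reactants: 13 (2S,3S)-3-[(1Z,3Z)-3-methyl-6-(TBS-oxy)hexa-1,3-dien-1-yl]-4-[(TBDPS-oxy)methyl]-1,2-bis(TES-oxy)pent-4-ene
Product: 14 (2S,3S)-3-[(1Z,3Z)-3-methyl-6-(TBS-oxy)hexa-1,3-dien-1-yl]-4-[(TBDPS-oxy)methyl]-2-(TES-oxy)pent-4-enal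
Conditions: (COCl)2, DMSO, CH2Cl2, −78 to −40 °C; Et3N, −78 to 0 °C
Reagents that add atoms: none
Why: Swern oxidation of a bis-TES ether: the primary TES ether is cleaved by the chlorosulfonium reagent and oxidised in the same operation, whereas the secondary TES, primary TBS and TBDPS ethers should survive and the low temperature keeps the α-silyloxy aldehyde configurationally intact.

Step 10
Reactants: 14 (2S,3S)-3-[(1Z,3Z)-3-methyl-6-(TBS-oxy)hexa-1,3-dien-1-yl]-4-[(TBDPS-oxy)methyl]-2-(TES-oxy)pent-4-enal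
Product: 15 (2Z,4S,5S,6Z,8Z)-2-iodo-8-methyl-11-(TBS-oxy)-5-[3-(TBDPS-oxy)prop-1-en-2-yl]-4-(TES-oxy)undeca-2,6,8-triene
Conditions: [Ph3PEt]I, n-BuLi, THF, rt; I2, −78 °C; NaN(SiMe3)2, −20 °C; then 14, −78 °C to rt
Reagents that add atoms: ethyltriphenylphosphonium iodide, CC[P+](c1ccccc1)(c1ccccc1)c1ccccc1.[I-]; iodine, II
Why: Stork–Zhao olefination as in step 4 should give the (Z)-2-iodoalkene C9=C10 with iodine cis to C8, the geometry the ring closure needs.

Step 11
Reactants: 15 (2Z,4S,5S,6Z,8Z)-2-iodo-8-methyl-11-(TBS-oxy)-5-[3-(TBDPS-oxy)prop-1-en-2-yl]-4-(TES-oxy)undeca-2,6,8-triene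
Product: 16 (2Z,4S,5S,6Z,8Z)-2-iodo-8-methyl-11-(TBS-oxy)-5-[3-(TBDPS-oxy)prop-1-en-2-yl]undeca-2,6,8-trien-4-ol
Conditions: PPTS (0.2 equiv), MeOH–CH2Cl2, 0 °C
Reagents that add atoms: none
Why: Acid-catalysed methanolysis (selective desilylation) should remove the secondary TES ether faster than the primary TBS and the TBDPS ethers.

Step 12
Reactants: 16 (2Z,4S,5S,6Z,8Z)-2-iodo-8-methyl-11-(TBS-oxy)-5-[3-(TBDPS-oxy)prop-1-en-2-yl]undeca-2,6,8-trien-4-ol; 17 angelic acid [(2Z)-2-methylbut-2-enoic acid]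
Product: 19 (2Z,4S,5S,6Z,8Z)-2-iodo-8-methyl-11-(TBS-oxy)-5-[3-(TBDPS-oxy)prop-1-en-2-yl]undeca-2,6,8-trien-4-yl (2Z)-2-methylbut-2-enoate, via mixed anhydride 18 (not isolated)
Conditions: 17, 2,4,6-trichlorobenzoyl chloride, Et3N, toluene, rt; then 16, toluene, 80 °C
Reagents that add atoms: none
Why: Yamaguchi-type esterification through the 2,4,6-trichlorobenzoyl mixed anhydride, run without a nucleophilic catalyst, should acylate the hindered allylic alcohol at the angeloyl carbonyl with retention at C8 and without isomerisation of the angeloyl group to tigloyl.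

Step 13
Reactants: 19 (2Z,4S,5S,6Z,8Z)-2-iodo-8-methyl-11-(TBS-oxy)-5-[3-(TBDPS-oxy)prop-1-en-2-yl]undeca-2,6,8-trien-4-yl (2Z)-2-methylbut-2-enoate
Product: 20 (2Z,4S,5S,6Z,8Z)-11-hydroxy-2-iodo-8-methyl-5-[3-(TBDPS-oxy)prop-1-en-2-yl]undeca-2,6,8-trien-4-yl (2Z)-2-methylbut-2-enoate
Conditions: HF·pyridine, pyridine, THF, 0 °C to rt
Reagents that add atoms: none
Why: Buffered HF·pyridine should cleave the primary TBS ether selectively (the TBDPS ether is much slower) and leaves the angelate and the alkenyl iodide alone.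

Step 14
Reactants: 20 (2Z,4S,5S,6Z,8Z)-11-hydroxy-2-iodo-8-methyl-5-[3-(TBDPS-oxy)prop-1-en-2-yl]undeca-2,6,8-trien-4-yl (2Z)-2-methylbut-2-enoate
Product: 21 (2Z,4S,5S,6Z,8Z)-2-iodo-8-methyl-11-oxo-5-[3-(TBDPS-oxy)prop-1-en-2-yl]undeca-2,6,8-trien-4-yl (2Z)-2-methylbut-2-enoate
Conditions: Dess–Martin periodinane, NaHCO3, CH2Cl2, 0 °C; used at once
Reagents that add atoms: none
Why: Dess–Martin oxidation under bicarbonate buffer gives the aldehyde under near-neutral conditions, which should keep the C3=C4 bond from moving into conjugation.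

Step 15
Reactants: 21 (2Z,4S,5S,6Z,8Z)-2-iodo-8-methyl-11-oxo-5-[3-(TBDPS-oxy)prop-1-en-2-yl]undeca-2,6,8-trien-4-yl (2Z)-2-methylbut-2-enoate
Product: 22 (1S,7S,8R)-8-angeloyloxy-12-(TBDPS-oxy)germacra-3Z,5Z,9Z,11(13)-tetraen-1-ol
Conditions: CrCl2 (8 equiv), N-[2-(4-isopropyl-4,5-dihydrooxazol-2-yl)-6-methylphenyl]methanesulfonamide (single enantiomer, the antipode matched to 1S, 8.8 equiv), Et3N (8.8 equiv), THF, rt; NiCl2 (0.5 equiv); 21 added by syringe pump (final 2 mM), rt
Reagents that add atoms: none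
Why: Intramolecular Nozaki–Hiyama–Kishi reaction: zerovalent nickel inserts into the alkenyl iodide with retention, transmetalation gives an alkenyl species of trivalent chromium, and its addition to the aldehyde should close the ten-membered ring at C1–C10 under conditions that spare the angelate, while the new C1 carbinol is set by the chiral sulfonamide ligand on chromium.

Step 16
Reactants: 22 (1S,7S,8R)-8-angeloyloxy-12-(TBDPS-oxy)germacra-3Z,5Z,9Z,11(13)-tetraen-1-ol
Product: 23 (1S,7S,8R)-8-angeloyloxygermacra-3Z,5Z,9Z,11(13)-tetraene-1,12-diol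
Conditions: TBAF, AcOH (1:1), THF, 0 °C to rt
Reagents that add atoms: none
Why: Fluoride cleaves the remaining TBDPS ether, and buffering with AcOH should suppress migration of the angeloyl group to the freed hydroxyl.

Step 17
Reactants: 23 (1S,7S,8R)-8-angeloyloxygermacra-3Z,5Z,9Z,11(13)-tetraene-1,12-diol
Product: 25 (1S,7S,8R)-8-angeloyloxy-1-hydroxygermacra-3Z,5Z,9Z,11(13)-tetraen-12-oic acid, via enal 24 (not isolated)
Conditions: TEMPO (0.2 equiv), PhI(OAc)2 (1.2 equiv), CH2Cl2, rt; then t-BuOH–H2O, 2-methylbut-2-ene, NaH2PO4, NaClO2, 0 °C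
Reagents that add atoms: sodium chlorite, [Na+].[O-]Cl=O
Why: TEMPO/PhI(OAc)2 should oxidise the primary allylic alcohol in preference to the hindered secondary C1 alcohol, and Pinnick oxidation of the enal with a chlorine scavenger then gives the acrylic acid without touching the alkenes.

Step 18
Reactants: 25 (1S,7S,8R)-8-angeloyloxy-1-hydroxygermacra-3Z,5Z,9Z,11(13)-tetraen-12-oic acid
Product: 26 (1S,3S,6R,7R,8R)-3-acetoxy-8-angeloyloxy-1-hydroxygermacra-4Z,9Z,11(13)-trien-12,6-olide (CNP0319825.3)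
Conditions: Pd(OAc)2 (10 mol %), p-benzoquinone (2 equiv), AcOH–acetone (1:4), rt, no chloride source
Reagents that add atoms: acetic acid, CC(=O)O
Why: Divalent palladium binds the C3=C4–C5=C6 diene on the face opposite to the C7 side chain and the C12 carboxylate adds to C6 anti to the metal, giving an η3-allylpalladium species over C3–C4–C5; benzoquinone then triggers migration of a palladium-bound acetate to C3 on the metal face and reoxidises the zerovalent palladium that is released. The closest known reaction type is the chloride-free palladium-catalysed 1,4-acetoxylactonization of cyclic 1,3-dienes that carry a carboxylic acid on the carbon next to the diene, which gives cis-fused γ-lactones with a trans-1,4 acetate. The γ-lactone closes in the 5-exo-trig mode. C6 is controlled by C7: the tether C7–C11–C12 reaches C6 only on its own face, so the lactone should be cis-fused (6R); C3 is controlled by the metal, which sits opposite the new C6–O bond and delivers acetate on its own face, hence trans to the lactone oxygen (3S). The step needs 1,4- over 1,2-addition and reaction at the diene only: the inductive effect of the new C6–O bond directs acetate to the distal allyl terminus C3, the isolated C9=C10 alkene and the two acrylate-type alkenes are poor ligands for the electrophilic metal, and the anti,anti allyl geometry imposed by the ten-membered ring returns C4=C5 as Z.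

**Compound list**

1 | 2-bromoprop-2-en-1-ol | OCC(Br)=C | starting material
2 | [(2-bromoprop-2-en-1-yl)oxy](tert-butyl)diphenylsilane | C=C(Br)CO[Si](c1ccccc1)(c1ccccc1)C(C)(C)C | intermediate
3 | (2E)-3-(tributylstannyl)prop-2-en-1-ol | OC/C=C/[Sn](CCCC)(CCCC)CCCC | starting material
4 | (2E)-4-[(TBDPS-oxy)methyl]penta-2,4-dien-1-ol | OC/C=C/C(=C)CO[Si](c1ccccc1)(c1ccccc1)C(C)(C)C | intermediate
5 | {(2R,3R)-3-[3-(TBDPS-oxy)prop-1-en-2-yl]oxiran-2-yl}methanol | OC[C@H]1O[C@@H]1C(=C)CO[Si](c1ccccc1)(c1ccccc1)C(C)(C)C | intermediate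
6 | 3-(TBS-oxy)propanal | O=CCCO[Si](C)(C)C(C)(C)C | starting material
7 | tert-butyl{[(3Z)-4-iodopent-3-en-1-yl]oxy}dimethylsilane | C/C(I)=C/CCO[Si](C)(C)C(C)(C)C | intermediate
8 | tert-butyl(dimethyl){[(3Z)-4-methylhex-3-en-5-yn-1-yl]oxy}silane | C#C/C(C)=C\CCO[Si](C)(C)C(C)(C)C | intermediate
9 | lithium acetylide of 8 | [Li]C#C/C(C)=C\CCO[Si](C)(C)C(C)(C)C | intermediate
10 | diethyl[(3Z)-3-methyl-6-(TBS-oxy)hex-3-en-1-yn-1-yl]alumane | CC[Al](CC)C#C/C(C)=C\CCO[Si](C)(C)C(C)(C)C | intermediate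
11 | (2S,3S)-3-[(3Z)-3-methyl-6-(TBS-oxy)hex-3-en-1-yn-1-yl]-4-[(TBDPS-oxy)methyl]pent-4-ene-1,2-diol | CC(C)(C)[Si](C)(C)OCC/C=C(C)\C#C[C@@H](C(=C)CO[Si](c1ccccc1)(c1ccccc1)C(C)(C)C)[C@H](O)CO | intermediate
12 | (2S,3S)-3-[(1Z,3Z)-3-methyl-6-(TBS-oxy)hexa-1,3-dien-1-yl]-4-[(TBDPS-oxy)methyl]pent-4-ene-1,2-diol | CC(C)(C)[Si](C)(C)OCC/C=C(C)\C=C/[C@@H](C(=C)CO[Si](c1ccccc1)(c1ccccc1)C(C)(C)C)[C@H](O)CO | intermediate
13 | (2S,3S)-3-[(1Z,3Z)-3-methyl-6-(TBS-oxy)hexa-1,3-dien-1-yl]-4-[(TBDPS-oxy)methyl]-1,2-bis(TES-oxy)pent-4-ene | CC(C)(C)[Si](C)(C)OCC/C=C(C)\C=C/[C@@H](C(=C)CO[Si](c1ccccc1)(c1ccccc1)C(C)(C)C)[C@H](O[Si](CC)(CC)CC)CO[Si](CC)(CC)CC | intermediate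
14 | (2S,3S)-3-[(1Z,3Z)-3-methyl-6-(TBS-oxy)hexa-1,3-dien-1-yl]-4-[(TBDPS-oxy)methyl]-2-(TES-oxy)pent-4-enal | CC(C)(C)[Si](C)(C)OCC/C=C(C)\C=C/[C@@H](C(=C)CO[Si](c1ccccc1)(c1ccccc1)C(C)(C)C)[C@H](O[Si](CC)(CC)CC)C=O | intermediate
15 | (2Z,4S,5S,6Z,8Z)-2-iodo-8-methyl-11-(TBS-oxy)-5-[3-(TBDPS-oxy)prop-1-en-2-yl]-4-(TES-oxy)undeca-2,6,8-triene | CC(C)(C)[Si](C)(C)OCC/C=C(C)\C=C/[C@@H](C(=C)CO[Si](c1ccccc1)(c1ccccc1)C(C)(C)C)[C@H](O[Si](CC)(CC)CC)/C=C(/C)I | intermediate
16 | (2Z,4S,5S,6Z,8Z)-2-iodo-8-methyl-11-(TBS-oxy)-5-[3-(TBDPS-oxy)prop-1-en-2-yl]undeca-2,6,8-trien-4-ol | CC(C)(C)[Si](C)(C)OCC/C=C(C)\C=C/[C@@H](C(=C)CO[Si](c1ccccc1)(c1ccccc1)C(C)(C)C)[C@H](O)/C=C(/C)I | intermediate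
17 | angelic acid, (2Z)-2-methylbut-2-enoic acid | C/C=C(/C)C(=O)O | starting material
18 | (2Z)-2-methylbut-2-enoic 2,4,6-trichlorobenzoic anhydride | C/C=C(/C)C(=O)OC(=O)c1c(Cl)cc(Cl)cc1Cl | intermediate
19 | (2Z,4S,5S,6Z,8Z)-2-iodo-8-methyl-11-(TBS-oxy)-5-[3-(TBDPS-oxy)prop-1-en-2-yl]undeca-2,6,8-trien-4-yl (2Z)-2-methylbut-2-enoate | CC(C)(C)[Si](C)(C)OCC/C=C(C)\C=C/[C@@H](C(=C)CO[Si](c1ccccc1)(c1ccccc1)C(C)(C)C)[C@H](OC(=O)/C(C)=C\C)/C=C(/C)I | intermediate
20 | (2Z,4S,5S,6Z,8Z)-11-hydroxy-2-iodo-8-methyl-5-[3-(TBDPS-oxy)prop-1-en-2-yl]undeca-2,6,8-trien-4-yl (2Z)-2-methylbut-2-enoate | OCC/C=C(C)\C=C/[C@@H](C(=C)CO[Si](c1ccccc1)(c1ccccc1)C(C)(C)C)[C@H](OC(=O)/C(C)=C\C)/C=C(/C)I | intermediate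
21 | (2Z,4S,5S,6Z,8Z)-2-iodo-8-methyl-11-oxo-5-[3-(TBDPS-oxy)prop-1-en-2-yl]undeca-2,6,8-trien-4-yl (2Z)-2-methylbut-2-enoate | O=CC/C=C(C)\C=C/[C@@H](C(=C)CO[Si](c1ccccc1)(c1ccccc1)C(C)(C)C)[C@H](OC(=O)/C(C)=C\C)/C=C(/C)I | intermediate
22 | (1S,7S,8R)-8-angeloyloxy-12-(TBDPS-oxy)germacra-3Z,5Z,9Z,11(13)-tetraen-1-ol | O[C@H]1C/C=C(C)\C=C/[C@@H](C(=C)CO[Si](c2ccccc2)(c2ccccc2)C(C)(C)C)[C@H](OC(=O)/C(C)=C\C)/C=C1/C | intermediate
23 | (1S,7S,8R)-8-angeloyloxygermacra-3Z,5Z,9Z,11(13)-tetraene-1,12-diol | O[C@H]1C/C=C(C)\C=C/[C@@H](C(=C)CO)[C@H](OC(=O)/C(C)=C\C)/C=C1/C | intermediate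
24 | (1S,7S,8R)-8-angeloyloxy-1-hydroxygermacra-3Z,5Z,9Z,11(13)-tetraen-12-al | O[C@H]1C/C=C(C)\C=C/[C@@H](C(=C)C=O)[C@H](OC(=O)/C(C)=C\C)/C=C1/C | intermediate
25 | (1S,7S,8R)-8-angeloyloxy-1-hydroxygermacra-3Z,5Z,9Z,11(13)-tetraen-12-oic acid | O[C@H]1C/C=C(C)\C=C/[C@@H](C(=C)C(=O)O)[C@H](OC(=O)/C(C)=C\C)/C=C1/C | intermediate
26 | (1S,3S,6R,7R,8R)-3-acetoxy-8-angeloyloxy-1-hydroxygermacra-4Z,9Z,11(13)-trien-12,6-olide | C=C1C(=O)O[C@@H]2/C=C(/C)[C@@H](OC(C)=O)C[C@H](O)/C(C)=C\[C@@H](OC(=O)/C(C)=C\C)[C@H]12 | target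

**Count and risks**

Total step count: 18. Longest linear sequence: 16 steps (steps 1–3, then 6–18); the second branch (steps 4–5) joins at step 6.

Step 18 (key step). What may go wrong: addition across the diene in the 1,2-sense or on the wrong face, or capture of the cisoid ring diene by benzoquinone in a Diels–Alder reaction before palladium acts. Fallback, setting out from 25 and coming back at 26: iodolactonization of 25 (I2, NaHCO3, MeCN, 0 °C) should give the 5-iodo-12,6-olide F1 by anti addition, with the lactone oxygen entering C6 on the face of the C7 side chain and iodine at C5 on the other face. Treatment of F1 with AgOAc in AcOH then replaces the allylic iodide by acetate with allylic transposition, the acetate entering at C3 on the face that iodide leaves. This gives 26 in two steps by halolactonization and silver-assisted allylic substitution instead of the palladium-catalysed oxidation.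

Step 15 (ring closure). What may go wrong: poor facial selectivity at C1 in the ring-closing addition, because the folded all-cis chain may override the ligand on chromium. Fallback, setting out from 22 (as the mixture of C1 epimers) and coming back at 22 (single 1S epimer): Dess–Martin oxidation of the mixture (NaHCO3, CH2Cl2, 0 °C) gives the ring enone F2, and Corey–Bakshi–Shibata reduction of F2 with (R)-2-methyl-CBS-oxazaborolidine and catecholborane (toluene, −78 °C) should deliver hydride to the face that gives the (1S) alcohol, the C10 alkenyl group acting as the large and C2H2 as the small substituent. The stereocentre is then set by reagent-controlled reduction and not in the C–C bond formation.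

Step 12 (angelate). What may go wrong: isomerisation of the angeloyl group to the tigloyl group, or slow acyl transfer to the hindered C8 alcohol. Fallback, setting out from 16 and coming back at 19: esterification of 16 with 2-[bis(2,2,2-trifluoroethoxy)phosphoryl]propanoic acid (DCC, DMAP, CH2Cl2, 0 °C) gives the phosphonate ester F3, and Still–Gennari olefination of F3 with acetaldehyde (KN(SiMe3)2, 18-crown-6, THF, −78 °C) should build the (Z)-2-methylbut-2-enoate directly on O8 under kinetic control, so that no preformed angeloyl donor is needed.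

**Further compounds**

F1 | step 18 | (1S,5S,6S,7S,8R)-8-angeloyloxy-1-hydroxy-5-iodogermacra-3Z,9Z,11(13)-trien-12,6-olide (iodine at C5 trans to O6) | C=C1C(=O)O[C@@H]2[C@@H](I)/C(C)=C\C[C@H](O)/C(C)=C\[C@@H](OC(=O)/C(C)=C\C)[C@H]12
F2 | step 15 | (7S,8R)-8-angeloyloxy-12-(TBDPS-oxy)germacra-3Z,5Z,9Z,11(13)-tetraen-1-one | O=C1C/C=C(C)\C=C/[C@@H](C(=C)CO[Si](c2ccccc2)(c2ccccc2)C(C)(C)C)[C@H](OC(=O)/C(C)=C\C)/C=C1/C
F3 | step 12 | (2Z,4S,5S,6Z,8Z)-2-iodo-8-methyl-11-(TBS-oxy)-5-[3-(TBDPS-oxy)prop-1-en-2-yl]undeca-2,6,8-trien-4-yl 2-[bis(2,2,2-trifluoroethoxy)phosphoryl]propanoate | CC(C)(C)[Si](C)(C)OCC/C=C(C)\C=C/[C@@H](C(=C)CO[Si](c1ccccc1)(c1ccccc1)C(C)(C)C)[C@H](OC(=O)C(C)P(=O)(OCC(F)(F)F)OCC(F)(F)F)/C=C(/C)I
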